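**Retrosynthetic overview**
- The target is cut at the bond between lactam C3 and the dienone ring. This is the last step: a chiral-phosphoric-acid-catalysed amidoalkylation of an achiral dienone enol by the N-acylimine released from a racemic hydroxylactam. It sets the only stereocentre.
- Dienone enol: the six-membered carbocycle is bought as 5-methylcyclohexane-1,3-dione. The two prenyl groups go on one at a time by Stork–Danheiser α'-alkylation, and the ring double bond comes from a selenoxide elimination.
- Hydroxylactam: 3-methoxyphthalic anhydride is converted to the imide, which is reduced at the carbonyl next to the methoxy group.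
- Ring order: the benzene ring and the carbocycle are present from the start; the five-membered nitrogen ring is the only ring closed (step 5); the coupling forms no ring.

Assumption: the (R)-configured phosphoric acid is taken to direct the enol to the Si face of C3 of the N-acylimine, which gives (3R); if the first run gives the (3S) product, the (S)-catalyst is used with nothing else changed.

**Step 1**
Reactants: 1 5-methylcyclohexane-1,3-dione
Product: 2 3-ethoxy-5-methylcyclohex-2-en-1-one (racemic)
Conditions: EtOH (5 equiv), p-TsOH·H2O (2 mol %), toluene, reflux, Dean–Stark, 6 h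
Reagents that add atoms: ethanol, CCO
Why: Acid-catalysed vinylogous esterification (enol ether formation) of a cyclic 1,3-dione with azeotropic removal of water; the two carbonyls of 1 are equivalent, so one regioisomer forms, and its racemic C5 centre is erased in step 4.

**Step 2**
Reactants: 2 3-ethoxy-5-methylcyclohex-2-en-1-one; 3 prenyl bromide (1-bromo-3-methylbut-2-ene)
Product: 4 3-ethoxy-5-methyl-6-(3-methylbut-2-en-1-yl)cyclohex-2-en-1-one (racemic, mainly trans)
Conditions: LiN(iPr)2 (1.1 equiv), THF, −78 °C, 45 min; 3 (1.2 equiv), −78 → 0 °C, 3 h; aq. NH4Cl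
Reagents that add atoms: none
Why: Stork–Danheiser kinetic α'-alkylation, in which LiN(iPr)2 removes only the C6 proton of the vinylogous ester and the allylic bromide alkylates the enolate at carbon; the C6 centre formed here becomes non-stereogenic in step 3.

**Step 3**
Reactants: 4 3-ethoxy-5-methyl-6-(3-methylbut-2-en-1-yl)cyclohex-2-en-1-one; 3 prenyl bromide (1-bromo-3-methylbut-2-ene)
Product: 6 5-methyl-4,4-bis(3-methylbut-2-en-1-yl)cyclohexane-1,3-dione (racemic), via diprenyl enol ether 5 (not isolated)
Conditions: LiN(iPr)2 (1.2 equiv), THF, −78 °C, 1 h; 3 (1.5 equiv), DMPU (3 equiv), −78 °C → rt, 12 h; then 2 M HCl, THF, rt, 3 h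
Reagents that add atoms: water, O
Why: A second Stork–Danheiser α'-alkylation (the remaining tertiary C6 proton of 4 is still the kinetic site and DMPU makes the hindered enolate reactive enough to build the quaternary carbon), followed in the same flask by dilute-acid hydrolysis of the enol ether at the unhindered C3, which leaves the trisubstituted alkenes untouched; no stereocentre that survives is formed.

**Step 4**
Reactants: 6 5-methyl-4,4-bis(3-methylbut-2-en-1-yl)cyclohexane-1,3-dione
Product: 9 3-hydroxy-5-methyl-6,6-bis(3-methylbut-2-en-1-yl)cyclohexa-2,4-dien-1-one, via selenide 7 (not isolated), via selenoxide 8 (not isolated)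
Conditions: LiN(iPr)2 (2.3 equiv), THF/DMPU, −78 → 0 °C; PhSeCl (1.05 equiv), −78 °C; 1 M HCl quench; then 30% H2O2 (3 equiv), pyridine (2 equiv), CH2Cl2, 0 °C → rt
Reagents that add atoms: none
Why: γ-Selenenylation of a β-diketone dianion followed by selenoxide syn-elimination: the second deprotonation can only occur at C6 because C4 is quaternary, the dianion takes up PhSe at that carbon, and selenoxide 8 eliminates towards its only β-hydrogen (C5–H) at or below room temperature to give the achiral vinylogous acid 9, which cannot aromatise because of the quaternary carbon.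

**Step 5**
Reactants: 10 3-methoxyphthalic anhydride
Product: 11 3-methoxyphthalimide (4-methoxyisoindoline-1,3-dione)
Conditions: urea (1.1 equiv), neat melt, 140 °C, 1 h
Reagents that add atoms: urea, NC(N)=O
Why: Classical imide formation in which ammonia released from urea opens the anhydride and the phthalamic acid cyclodehydrates in the melt; both modes of ring opening lead to the same imide.

**Step 6**
Reactants: 11 3-methoxyphthalimide
Product: 12 3-hydroxy-4-methoxyisoindolin-1-one (racemic hemiaminal)
Conditions: NaBH4 (2.0 equiv), MeOH/CH2Cl2 (1:1), −10 → 0 °C, 1 h; 1 M HCl to pH 5 at 0 °C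
Reagents that add atoms: none
Why: Partial hydride reduction of a cyclic imide to the hydroxylactam; the carbonyl next to the methoxy group is expected to be the one reduced, by analogy with N-alkyl 3-alkoxyphthalimides (sodium chelation between the methoxy oxygen and that carbonyl), low temperature prevents ring opening and over-reduction, the regiochemistry is checked by the OMe/H3 NOE, and the racemic hemiaminal centre is erased in step 7.

**Step 7**
Reactants: 9 3-hydroxy-5-methyl-6,6-bis(3-methylbut-2-en-1-yl)cyclohexa-2,4-dien-1-one (1.2 equiv); 12 3-hydroxy-4-methoxyisoindolin-1-one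
Product: 14 (3R)-3-[2-hydroxy-4-methyl-5,5-bis(3-methylbut-2-en-1-yl)-6-oxocyclohexa-1,3-dien-1-yl]-4-methoxy-2,3-dihydro-1H-isoindol-1-one, via N-acylimine 13 (not isolated)
Conditions: (R)-TRIP [(R)-3,3'-bis(2,4,6-triisopropylphenyl)-1,1'-binaphthyl-2,2'-diyl hydrogen phosphate] (10 mol %), 5 Å molecular sieves, toluene/CH2Cl2 (2:1), −20 °C, 48 h
Reagents that add atoms: none
Why: Proposed new method: a chiral-phosphoric-acid-catalysed aza-Friedel–Crafts (Mannich-type amidoalkylation) in which the acid dehydrates 12 to the N–H acylimine 13 (an acyliminium phosphate pair stabilised by the ortho methoxy group) and then holds both partners, P–O–H···N of 13 and P=O···H–O of enol 9, so that C2 of 9 (its only nucleophilic carbon) adds to the Si face of C3 inside the pocket of the triisopropylphenyl groups and sets the (R) centre; the closest known reactions are the phosphoric-acid-catalysed Mannich addition of acetylacetone to N-Boc aldimines and the additions of indoles and thiols to N-acylimines from 3-aryl-3-hydroxyisoindolinones, whereas neither a 3-unsubstituted N–H isoindolinone acylimine with a peri substituent nor a dearomatised 6,6-dialkyl-3-hydroxycyclohexadienone carbon nucleophile has been used in this way.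

**Compound list**
1 | 5-methylcyclohexane-1,3-dione | CC1CC(=O)CC(=O)C1 | starting material
2 | 3-ethoxy-5-methylcyclohex-2-en-1-one (racemic) | CCOC1=CC(=O)CC(C)C1 | intermediate
3 | prenyl bromide (1-bromo-3-methylbut-2-ene) | CC(C)=CCBr | starting material
4 | 3-ethoxy-5-methyl-6-(3-methylbut-2-en-1-yl)cyclohex-2-en-1-one (racemic, mainly trans) | CCOC1=CC(=O)C(CC=C(C)C)C(C)C1 | intermediate
5 | 3-ethoxy-5-methyl-6,6-bis(3-methylbut-2-en-1-yl)cyclohex-2-en-1-one (racemic; formed in the flask in step 3) | CCOC1=CC(=O)C(CC=C(C)C)(CC=C(C)C)C(C)C1 | intermediate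
6 | 5-methyl-4,4-bis(3-methylbut-2-en-1-yl)cyclohexane-1,3-dione (racemic) | CC1CC(=O)CC(=O)C1(CC=C(C)C)CC=C(C)C | intermediate
7 | 5-methyl-4,4-bis(3-methylbut-2-en-1-yl)-6-(phenylselanyl)cyclohexane-1,3-dione (formed in the flask in step 4) | CC1C([Se]c2ccccc2)C(=O)CC(=O)C1(CC=C(C)C)CC=C(C)C | intermediate
8 | 5-methyl-4,4-bis(3-methylbut-2-en-1-yl)-6-(phenylseleninyl)cyclohexane-1,3-dione (formed in the flask in step 4) | CC1C([Se](=O)c2ccccc2)C(=O)CC(=O)C1(CC=C(C)C)CC=C(C)C | intermediate
9 | 3-hydroxy-5-methyl-6,6-bis(3-methylbut-2-en-1-yl)cyclohexa-2,4-dien-1-one (achiral) | CC1=CC(O)=CC(=O)C1(CC=C(C)C)CC=C(C)C | intermediate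
10 | 3-methoxyphthalic anhydride (4-methoxy-2-benzofuran-1,3-dione) | COc1cccc2C(=O)OC(=O)c12 | starting material
11 | 3-methoxyphthalimide (4-methoxyisoindoline-1,3-dione) | COc1cccc2C(=O)NC(=O)c12 | intermediate
12 | 3-hydroxy-4-methoxyisoindolin-1-one (racemic) | COc1cccc2C(=O)NC(O)c12 | intermediate
13 | 4-methoxy-1H-isoindol-1-one (N-acylimine, formed in the flask in step 7) | COc1cccc2C(=O)N=Cc12 | intermediate
14 | (3R)-3-[2-hydroxy-4-methyl-5,5-bis(3-methylbut-2-en-1-yl)-6-oxocyclohexa-1,3-dien-1-yl]-4-methoxy-2,3-dihydro-1H-isoindol-1-one (CNP0508988.2, drawn as the given tautomer) | COc1cccc2c1[C@H](C1=C(O)C=C(C)C(CC=C(C)C)(CC=C(C)C)C1=O)NC2=O | target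

**Totals**
Total step count: 7. Longest linear sequence: 5 steps (steps 1, 2, 3, 4 and 7); steps 5 and 6 form the second branch.

**Three steps most likely to fail**

Step 7 (the proposed new coupling). The risks are: a racemic background reaction promoted by the acidity of 9 itself; low selectivity with an N–H acylimine that carries a peri methoxy group; and loss of enantiopurity in 14 by acid-mediated ring opening and re-closure (retro-Mannich). The sense of induction also has to be confirmed, by X-ray or circular dichroism. The fallback uses known chemistry, sets out from 9 and 12 and comes back at 14. The two are combined with p-TsOH·H2O (10 mol %) in CH2Cl2 at room temperature, the long-established acid-mediated α-amidoalkylation of an enolised 1,3-dicarbonyl by an N-acyliminium ion. This gives racemic 3-[2-hydroxy-4-methyl-5,5-bis(3-methylbut-2-en-1-yl)-6-oxocyclohexa-1,3-dien-1-yl]-4-methoxyisoindolin-1-one F1. Preparative supercritical-fluid chromatography on an amylose tris(3,5-dimethylphenylcarbamate) phase then separates 14 from its mirror image, (3S)-3-[2-hydroxy-4-methyl-5,5-bis(3-methylbut-2-en-1-yl)-6-oxocyclohexa-1,3-dien-1-yl]-4-methoxyisoindolin-1-one F2.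

Step 4 (dianion selenenylation and selenoxide elimination). The risks are that electrophilic selenium attacks the nucleophilic C2 of the dione or the prenyl alkenes, and that 9 is sensitive to heat (Cope rearrangement to a phenol), so it must be kept below about 40 °C. The fallback sets out from 3 and comes back at 9. It avoids the oxidation by building the ring from an acyclic precursor that is already at the right oxidation level. Pentane-2,4-dione is alkylated twice at C3 with 3 (K2CO3, acetone, reflux) to give 3,3-bis(3-methylbut-2-en-1-yl)pentane-2,4-dione F3. Soft-enolisation C-acylation of one methyl ketone (MgBr2·OEt2, iPr2NEt, 1-acetylbenzotriazole, CH2Cl2, rt) gives 3,3-bis(3-methylbut-2-en-1-yl)heptane-2,4,6-trione F4. DBU in toluene then forms the enolate of the 4,6-diketone, whose terminal carbon adds to the only free ketone (C2), as in the classical cyclisation of heptane-2,4,6-trione to orcinol. This gives the aldol 5-hydroxy-5-methyl-4,4-bis(3-methylbut-2-en-1-yl)cyclohexane-1,3-dione F5, which loses water on acidification to give 9.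

Step 3 (second prenylation and hydrolysis). The risk lies in the alkylation, in which a fully substituted lithium enolate must attack an allylic bromide next to the methyl-bearing carbon; γ-deprotonation, O-alkylation or a stalled reaction may compete. The fallback sets out from 4 and comes back at 5. It replaces the bimolecular enolate alkylation by an intramolecular, palladium-mediated delivery of the allyl unit. The enolate of 4 (LiN(iPr)2, THF/TMEDA, −78 °C) is trapped on oxygen with allyl chloroformate to give prop-2-en-1-yl 5-ethoxy-3-methyl-2-(3-methylbut-2-en-1-yl)cyclohexa-1,5-dien-1-yl carbonate F6. Pd(PPh3)4 (5 mol %, a zerovalent palladium complex) in THF at room temperature then brings about decarboxylative Tsuji allylation, in which the enolate and the allyl cation partner are generated together and recombine at the hindered carbon, giving 3-ethoxy-5-methyl-6-(3-methylbut-2-en-1-yl)-6-(prop-2-en-1-yl)cyclohex-2-en-1-one F7. Cross-metathesis of F7 with 2-methylbut-2-ene as co-solvent (second-generation Grubbs catalyst, RuCl2(=CHPh)(H2IMes)(PCy3), 5 mol %, CH2Cl2, 40 °C) turns the allyl group into a prenyl group and gives 5, which is hydrolysed to 6 with 2 M HCl as in step 3.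

**Further compounds**
F1 | step 7 | racemic 3-[2-hydroxy-4-methyl-5,5-bis(3-methylbut-2-en-1-yl)-6-oxocyclohexa-1,3-dien-1-yl]-4-methoxyisoindolin-1-one | COc1cccc2c1C(C1=C(O)C=C(C)C(CC=C(C)C)(CC=C(C)C)C1=O)NC2=O
F2 | step 7 | (3S)-3-[2-hydroxy-4-methyl-5,5-bis(3-methylbut-2-en-1-yl)-6-oxocyclohexa-1,3-dien-1-yl]-4-methoxyisoindolin-1-one | COc1cccc2c1[C@@H](C1=C(O)C=C(C)C(CC=C(C)C)(CC=C(C)C)C1=O)NC2=O
F3 | step 4 | 3,3-bis(3-methylbut-2-en-1-yl)pentane-2,4-dione | CC(=O)C(CC=C(C)C)(CC=C(C)C)C(C)=O
F4 | step 4 | 3,3-bis(3-methylbut-2-en-1-yl)heptane-2,4,6-trione | CC(=O)CC(=O)C(CC=C(C)C)(CC=C(C)C)C(C)=O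
F5 | step 4 | 5-hydroxy-5-methyl-4,4-bis(3-methylbut-2-en-1-yl)cyclohexane-1,3-dione (racemic) | CC1(O)CC(=O)CC(=O)C1(CC=C(C)C)CC=C(C)C
F6 | step 3 | prop-2-en-1-yl 5-ethoxy-3-methyl-2-(3-methylbut-2-en-1-yl)cyclohexa-1,5-dien-1-yl carbonate (racemic) | CCOC1=CC(OC(=O)OCC=C)=C(CC=C(C)C)C(C)C1
F7 | step 3 | 3-ethoxy-5-methyl-6-(3-methylbut-2-en-1-yl)-6-(prop-2-en-1-yl)cyclohex-2-en-1-one (racemic, mixture of diastereomers) | CCOC1=CC(=O)C(CC=C)(CC=C(C)C)C(C)C1
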